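**Overview**

- Retrosynthesis: ring A (C1 carboxyl carbon, C2 OMe, C3 carbinol chain, C4‑H, C5‑H, C6 aryloxy) is cut at C1–C2, C5–C6 and C2–C3. This leads back to a vinylketene (from an α‑diazo enone carrying the chain) and an aryl ynol ether in which the diaryl ether oxygen already joins ring B to an sp carbon; no aryl–oxygen coupling is made on ring A.
- Enabling feature: ring A has four contiguous substituents (C6, C1, C2, C3) beside two adjacent CH positions (C4, C5), and its C2 and C6 oxygens are meta across C1. That is the resorcinol pattern a vinylketene/ynol ether benzannulation delivers, and the ether oxygen with three ortho neighbours is best bonded first to an unhindered alkyne carbon.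
- Forward order: ring B is bought intact; its phenol oxygen is made into a dichlorovinyl ether and then an alkynyl ether extended by one carbon (the future carboxyl). The chain is grown separately to the diazo enone. Ring A, the only ring formed, closes when the halves meet; oxidation to the acid and deprotection finish.
- Stereochemistry: the single (S) carbinol is C3 of (S)‑3‑hydroxy‑γ‑butyrolactone. None of its four bonds is made or broken, and the priority order (O, former lactone CH2O carbon, CH2, H), hence the S descriptor, holds throughout.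

Key step: step 13

Assumption: 2‑hydroxy‑3‑methoxy‑5‑methylbenzaldehyde is taken as a catalogue compound (it is also the ortho‑formylation product of 2‑methoxy‑4‑methylphenol).

Abbreviations: TBS = tert‑butyldimethylsilyl, TIPS = triisopropylsilyl, TES = triethylsilyl, Bn = benzyl, PPTS = pyridinium p‑toluenesulfonate. Ring A is numbered as in the target acid.

**Route**

Step 1
Reactants: 1 (S)‑3‑hydroxy‑γ‑butyrolactone [(4S)‑4‑hydroxyoxolan‑2‑one]
Product: 2 (2S)‑4‑methylpentane‑1,2,4‑triol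
Conditions: MeMgBr (4.5 equiv), THF, 0 °C → rt; H2O (minimum), filter, hot THF wash
Reagents that add atoms: methylmagnesium bromide, C[Mg]Br
Why: After the first equivalent has deprotonated the hydroxyl, double Grignard addition to the lactone carbonyl opens the ring to the gem‑dimethyl carbinol without touching any bond of the stereocentre.

Step 2
Reactants: 2 (2S)‑4‑methylpentane‑1,2,4‑triol
Product: 3 (2S)‑1,2,4‑tris(tert‑butyldimethylsilyloxy)‑4‑methylpentane
Conditions: TBSOTf (3.6 equiv), 2,6‑lutidine (5 equiv), CH2Cl2, 0 °C → rt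
Reagents that add atoms: tert‑butyldimethylsilyl trifluoromethanesulfonate, CC(C)(C)[Si](C)(C)OS(=O)(=O)C(F)(F)F
Why: Exhaustive silylation with a silyl triflate and a hindered pyridine base covers the primary, secondary and tertiary hydroxyls alike and makes the water‑soluble triol easy to handle.

Step 3
Reactants: 3 tris‑TBS ether
Product: 4 (2S)‑2,4‑bis(tert‑butyldimethylsilyloxy)‑4‑methylpentan‑1‑ol
Conditions: HF·pyridine, pyridine, THF, 0 °C
Reagents that add atoms: none
Why: Buffered HF·pyridine cleaves the least hindered primary silyl ether fastest (standard selective monodesilylation of a 1,2‑bis‑silyl ether), the secondary and tertiary ethers reacting far more slowly.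

Step 4
Reactants: 4 primary alcohol
Product: 5 (2S)‑2,4‑bis(tert‑butyldimethylsilyloxy)‑4‑methylpentanal
Conditions: Dess–Martin periodinane (1.3 equiv), pyridine, CH2Cl2, 0 °C → rt
Reagents that add atoms: none
Why: Dess–Martin oxidation under buffered, near‑neutral conditions should give the α‑silyloxy aldehyde without epimerisation or over‑oxidation; it is used at once.

Step 5
Reactants: 5 α‑silyloxy aldehyde; 6 1‑(triphenylphosphoranylidene)propan‑2‑one
Product: 7 (3E,5S)‑5,7‑bis(tert‑butyldimethylsilyloxy)‑7‑methyloct‑3‑en‑2‑one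
Conditions: CH2Cl2, 40 °C
Reagents that add atoms: none
Why: Wittig olefination with the stabilised acetonyl ylide is E‑selective and, being salt‑free and only weakly basic, should leave the α‑silyloxy stereocentre intact.

Step 6
Reactants: 7 enone
Product: 9 (3E,5S)‑5,7‑bis(tert‑butyldimethylsilyloxy)‑1‑diazo‑7‑methyloct‑3‑en‑2‑one, via trifluoroacetyl diketone 8 (not isolated)
Conditions: LiN(SiMe3)2 (1.1 equiv), THF, −78 °C; CF3CO2CH2CF3 (1.2 equiv); dilute HCl wash; then MsN3 (1.5 equiv), Et3N (1.5 equiv), H2O (1 equiv), MeCN, rt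
Reagents that add atoms: methanesulfonyl azide, CS(=O)(=O)N=[N+]=[N-]; 2,2,2‑trifluoroethyl trifluoroacetate, O=C(OCC(F)(F)F)C(F)(F)F (its CF3CO group is held only in 8)
Why: Detrifluoroacetylative diazo transfer (Danheiser protocol) relies on kinetic enolisation at the methyl group, Claisen trifluoroacetylation of that carbon and Regitz‑type transfer from the sulfonyl azide with loss of the trifluoroacetyl group, conditions under which the γ‑silyloxy centre is not enolised.

Step 7
Reactants: 10 2‑hydroxy‑3‑methoxy‑5‑methylbenzaldehyde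
Product: 11 2,3‑dihydroxy‑5‑methylbenzaldehyde
Conditions: BBr3 (2.2 equiv), CH2Cl2, −78 → 0 °C; H2O
Reagents that add atoms: none
Why: BBr3 demethylation cleaves the aryl methyl ether through the aryloxyborane while the aldehyde survives at low temperature.

Step 8
Reactants: 11 2,3‑dihydroxy‑5‑methylbenzaldehyde
Product: 12 3‑(benzyloxy)‑2‑hydroxy‑5‑methylbenzaldehyde
Conditions: NaH (2.2 equiv), DMSO, 20 °C; BnBr (1.0 equiv); dilute HCl
Reagents that add atoms: benzyl bromide, BrCc1ccccc1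
Why: In the dianion the C2 phenoxide is conjugated and chelated with the ortho‑formyl group, so Williamson alkylation with one equivalent of benzyl bromide should occur at the more nucleophilic C3 phenoxide.

Step 9
Reactants: 12 3‑(benzyloxy)‑2‑hydroxy‑5‑methylbenzaldehyde; 13 trichloroethylene
Product: 15 3‑(benzyloxy)‑2‑[(E)‑1,2‑dichlorovinyloxy]‑5‑methylbenzaldehyde, via dichloroacetylene 14 (not isolated)
Conditions: 13 (3 equiv), K2CO3 (2 equiv), DMF, 70 °C
Reagents that add atoms: none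
Why: Base‑induced loss of HCl from trichloroethylene gives dichloroacetylene in solution, and anti addition of the phenoxide followed by protonation is the established route to aryl (E)‑1,2‑dichlorovinyl ethers, so the crowded oxygen is bonded to an unhindered sp carbon.

Step 10
Reactants: 15 dichlorovinyl ether aldehyde
Product: 16 {3‑(benzyloxy)‑2‑[(E)‑1,2‑dichlorovinyloxy]‑5‑methylphenyl}methanol
Conditions: NaBH4, MeOH/THF, 0 °C
Reagents that add atoms: none
Why: Borohydride reduction of the aldehyde is chemoselective, the dichlorovinyl and benzyl ethers being inert to hydride.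

Step 11
Reactants: 16 benzylic alcohol
Product: 17 {3‑(benzyloxy)‑2‑[(E)‑1,2‑dichlorovinyloxy]‑5‑methylbenzyloxy}triisopropylsilane
Conditions: TIPSCl, imidazole, DMF, rt
Reagents that add atoms: chlorotriisopropylsilane, CC(C)[Si](Cl)(C(C)C)C(C)C
Why: Imidazole‑promoted silylation of the primary alcohol gives a robust TIPS ether that tolerates butyllithium and mild acid and stays distinct from the TES ether introduced next.

Step 12
Reactants: 17 TIPS‑protected dichlorovinyl ether; 18 formaldehyde (monomer cracked from paraformaldehyde)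
Product: 22 {3‑(benzyloxy)‑5‑methyl‑2‑[3‑(triethylsilyloxy)prop‑1‑ynyloxy]benzyloxy}triisopropylsilane, via chloroethynyl ether 19 (not isolated), via lithium aryloxyacetylide 20 (not isolated), via lithium propynolate 21 (not isolated)
Conditions: n‑BuLi (2.4 equiv), THF, −78 → −40 °C; CH2O (THF solution), −78 °C; Et3SiCl, −78 → 0 °C
Reagents that add atoms: chlorotriethylsilane, CC[Si](Cl)(CC)CC
Why: Dehydrochlorination and chlorine–lithium exchange give the lithium aryloxyacetylide (the established dichlorovinyl ether route to ynol ethers), which adds to formaldehyde, and silylating the alkoxide in the same flask avoids isolating the free aryloxypropargyl alcohol, which is prone to Meyer–Schuster rearrangement.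

Step 13
Reactants: 9 α‑diazo enone; 22 aryl ynol ether
Product: 27 3‑[2‑(benzyloxy)‑4‑methyl‑6‑(triisopropylsilyloxymethyl)phenoxy]‑6‑[(1S)‑1,3‑bis(tert‑butyldimethylsilyloxy)‑3‑methylbutyl]‑2‑(triethylsilyloxymethyl)phenol, via vinylketene 23 (not isolated), via cyclobutenone 24 (not isolated), via dienylketene 25 (not isolated), via cyclohexadienone 26 (not isolated)
Conditions: 9 (1.3 equiv), hν (300–350 nm, Pyrex), ClCH2CH2Cl, 25 °C; then 80 °C
Reagents that add atoms: none
Why: Irradiation of 9 expels N2 and Wolff rearrangement gives vinylketene 23, whose carbonyl carbon is attacked by the nucleophilic alkyne carbon of 22 (the one bearing CH2OSiEt3) in a regiospecific [2+2] cycloaddition that forms C1–C2 and C5–C6 and gives cyclobutenone 24. Heating opens 24 by reversible 4π electrocyclic cleavage to dienylketene 25, ring A closes by thermal disrotatory 6π electrocyclisation of the ketene carbon onto the alkene carbon bearing the chain (forming C2–C3), and tautomerisation of cyclohexadienone 26 gives phenol 27. The closest known reaction is the second‑generation Danheiser benzannulation (α‑diazo enone as vinylketene source, alkoxy‑ or siloxyalkyne as ketenophile), of which an aryloxyalkyne is a further member of the same ynol ether class. No stereocentre is created: the transient sp3 ring carbon of 26 is lost on aromatisation and the adjacent (S)‑silyloxy carbinol has no bond made or broken. The only selectivity required is the regiochemistry of the ketene–alkyne [2+2] step, which the oxygen polarisation of the ynol ether fixes so that the aryloxy carbon bonds to the ketene α‑carbon and the ether oxygen ends at C6, meta to the new C2 hydroxyl with the carboxyl carbon between them. The substrate suits the step because the bulky 2,6‑disubstituted aryloxy group sits on a linear sp carbon and, unlike an alkyl ynol ether, offers no β‑hydrogen for retro‑ene loss of the alkyne at 80 °C.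

Step 14
Reactants: 27 ring A phenol
Product: 28 {6‑[2‑(benzyloxy)‑4‑methyl‑6‑(triisopropylsilyloxymethyl)phenoxy]‑3‑[(1S)‑1,3‑bis(tert‑butyldimethylsilyloxy)‑3‑methylbutyl]‑2‑methoxybenzyloxy}triethylsilane
Conditions: MeI, K2CO3, DMF, 25 °C
Reagents that add atoms: iodomethane, CI
Why: Williamson O‑methylation of the phenoxide with a small electrophile should proceed despite the two ortho groups, and all silyl ethers tolerate carbonate.

Step 15
Reactants: 28 ring A methyl ether
Product: 29 {6‑[2‑(benzyloxy)‑4‑methyl‑6‑(triisopropylsilyloxymethyl)phenoxy]‑3‑[(1S)‑1,3‑bis(tert‑butyldimethylsilyloxy)‑3‑methylbutyl]‑2‑methoxyphenyl}methanol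
Conditions: PPTS (0.2 equiv), MeOH/CH2Cl2, 0 °C
Reagents that add atoms: none
Why: Mild acid methanolysis removes the primary TES ether far faster than the TBS and TIPS ethers (standard selective TES cleavage).

Step 16
Reactants: 29 ring A benzylic alcohol
Product: 30 6‑[2‑(benzyloxy)‑4‑methyl‑6‑(triisopropylsilyloxymethyl)phenoxy]‑3‑[(1S)‑1,3‑bis(tert‑butyldimethylsilyloxy)‑3‑methylbutyl]‑2‑methoxybenzaldehyde
Conditions: Dess–Martin periodinane, pyridine, CH2Cl2, rt
Reagents that add atoms: none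
Why: Dess–Martin oxidation of the hindered benzylic alcohol should stop cleanly at the aldehyde under conditions that spare silyl and benzyl ethers.

Step 17
Reactants: 30 ring A aldehyde
Product: 31 6‑[2‑(benzyloxy)‑4‑methyl‑6‑(triisopropylsilyloxymethyl)phenoxy]‑3‑[(1S)‑1,3‑bis(tert‑butyldimethylsilyloxy)‑3‑methylbutyl]‑2‑methoxybenzoic acid
Conditions: NaClO2, NaH2PO4, 2‑methylbut‑2‑ene, t‑BuOH/H2O, rt
Reagents that add atoms: sodium chlorite, [Na+].[O-]Cl=O
Why: Pinnick oxidation converts even di‑ortho‑substituted aryl aldehydes to acids, and the alkene scavenger removes HOCl before it can chlorinate the electron‑rich rings.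

Step 18
Reactants: 31 protected benzoic acid
Product: 32 6‑[2‑hydroxy‑4‑methyl‑6‑(triisopropylsilyloxymethyl)phenoxy]‑3‑[(1S)‑1,3‑bis(tert‑butyldimethylsilyloxy)‑3‑methylbutyl]‑2‑methoxybenzoic acid
Conditions: H2 (1 atm), 10% Pd/C, EtOAc, rt
Reagents that add atoms: none
Why: Hydrogenolysis of the aryl benzyl ether over palladium on carbon is fast under neutral conditions, while the benzylic C–O bonds of both rings are shielded as bulky silyl ethers and the diaryl ether is inert.

Step 19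
Reactants: 32 silylated phenol acid
Product: 33 CNP0452050.2, 6‑[2‑hydroxy‑6‑(hydroxymethyl)‑4‑methylphenoxy]‑3‑[(1S)‑1,3‑dihydroxy‑3‑methylbutyl]‑2‑methoxybenzoic acid
Conditions: Bu4NF (8 equiv), THF, 25 → 50 °C; AcOH quench
Reagents that add atoms: none
Why: Fluoride‑mediated desilylation should remove the primary TIPS ether, the benzylic secondary TBS ether and, on warming, the tertiary TBS ether, the carboxylate and phenoxide formed in the basic medium being inert and the stereocentre untouched.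

**Compound list**

1 | (S)‑3‑hydroxy‑γ‑butyrolactone | O=C1C[C@H](O)CO1 | starting material
2 | (2S)‑4‑methylpentane‑1,2,4‑triol | OC[C@@H](O)CC(C)(C)O | intermediate
3 | (2S)‑1,2,4‑tris(tert‑butyldimethylsilyloxy)‑4‑methylpentane | CC(C)(C)[Si](C)(C)OC[C@@H](O[Si](C)(C)C(C)(C)C)CC(C)(C)O[Si](C)(C)C(C)(C)C | intermediate
4 | (2S)‑2,4‑bis(tert‑butyldimethylsilyloxy)‑4‑methylpentan‑1‑ol | OC[C@@H](O[Si](C)(C)C(C)(C)C)CC(C)(C)O[Si](C)(C)C(C)(C)C | intermediate
5 | (2S)‑2,4‑bis(tert‑butyldimethylsilyloxy)‑4‑methylpentanal | O=C[C@@H](O[Si](C)(C)C(C)(C)C)CC(C)(C)O[Si](C)(C)C(C)(C)C | intermediate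
6 | 1‑(triphenylphosphoranylidene)propan‑2‑one | CC(=O)C=P(c1ccccc1)(c1ccccc1)c1ccccc1 | starting material
7 | (3E,5S)‑5,7‑bis(tert‑butyldimethylsilyloxy)‑7‑methyloct‑3‑en‑2‑one | CC(=O)/C=C/[C@@H](O[Si](C)(C)C(C)(C)C)CC(C)(C)O[Si](C)(C)C(C)(C)C | intermediate
8 | (5E,7S)‑7,9‑bis(tert‑butyldimethylsilyloxy)‑1,1,1‑trifluoro‑9‑methyldec‑5‑ene‑2,4‑dione | O=C(CC(=O)/C=C/[C@@H](O[Si](C)(C)C(C)(C)C)CC(C)(C)O[Si](C)(C)C(C)(C)C)C(F)(F)F | intermediate (not isolated)
9 | (3E,5S)‑5,7‑bis(tert‑butyldimethylsilyloxy)‑1‑diazo‑7‑methyloct‑3‑en‑2‑one | [N-]=[N+]=CC(=O)/C=C/[C@@H](O[Si](C)(C)C(C)(C)C)CC(C)(C)O[Si](C)(C)C(C)(C)C | intermediate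
10 | 2‑hydroxy‑3‑methoxy‑5‑methylbenzaldehyde | COc1cc(C)cc(C=O)c1O | starting material
11 | 2,3‑dihydroxy‑5‑methylbenzaldehyde | Cc1cc(O)c(O)c(C=O)c1 | intermediate
12 | 3‑(benzyloxy)‑2‑hydroxy‑5‑methylbenzaldehyde | O=Cc1cc(C)cc(OCc2ccccc2)c1O | intermediate
13 | trichloroethylene | ClC=C(Cl)Cl | starting material
14 | dichloroacetylene | ClC#CCl | intermediate (not isolated)
15 | 3‑(benzyloxy)‑2‑[(E)‑1,2‑dichlorovinyloxy]‑5‑methylbenzaldehyde | Cc1cc(C=O)c(O/C(Cl)=C\Cl)c(OCc2ccccc2)c1 | intermediate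
16 | {3‑(benzyloxy)‑2‑[(E)‑1,2‑dichlorovinyloxy]‑5‑methylphenyl}methanol | Cc1cc(CO)c(O/C(Cl)=C\Cl)c(OCc2ccccc2)c1 | intermediate
17 | {3‑(benzyloxy)‑2‑[(E)‑1,2‑dichlorovinyloxy]‑5‑methylbenzyloxy}triisopropylsilane | Cc1cc(CO[Si](C(C)C)(C(C)C)C(C)C)c(O/C(Cl)=C\Cl)c(OCc2ccccc2)c1 | intermediate
18 | formaldehyde | C=O | starting material
19 | {3‑(benzyloxy)‑2‑(chloroethynyloxy)‑5‑methylbenzyloxy}triisopropylsilane | Cc1cc(CO[Si](C(C)C)(C(C)C)C(C)C)c(OC#CCl)c(OCc2ccccc2)c1 | intermediate (not isolated)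
20 | lithium 2‑[2‑(benzyloxy)‑4‑methyl‑6‑(triisopropylsilyloxymethyl)phenoxy]ethynide | Cc1cc(CO[Si](C(C)C)(C(C)C)C(C)C)c(OC#C[Li])c(OCc2ccccc2)c1 | intermediate (not isolated)
21 | lithium 3‑[2‑(benzyloxy)‑4‑methyl‑6‑(triisopropylsilyloxymethyl)phenoxy]prop‑2‑yn‑1‑olate | Cc1cc(CO[Si](C(C)C)(C(C)C)C(C)C)c(OC#CCO[Li])c(OCc2ccccc2)c1 | intermediate (not isolated)
22 | {3‑(benzyloxy)‑5‑methyl‑2‑[3‑(triethylsilyloxy)prop‑1‑ynyloxy]benzyloxy}triisopropylsilane | Cc1cc(CO[Si](C(C)C)(C(C)C)C(C)C)c(OC#CCO[Si](CC)(CC)CC)c(OCc2ccccc2)c1 | intermediate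
23 | (3E,5S)‑5,7‑bis(tert‑butyldimethylsilyloxy)‑7‑methylocta‑1,3‑dien‑1‑one (vinylketene) | O=C=C/C=C/[C@@H](O[Si](C)(C)C(C)(C)C)CC(C)(C)O[Si](C)(C)C(C)(C)C | intermediate (not isolated)
24 | 3‑[2‑(benzyloxy)‑4‑methyl‑6‑(triisopropylsilyloxymethyl)phenoxy]‑4‑[(1E,3S)‑3,5‑bis(tert‑butyldimethylsilyloxy)‑5‑methylhex‑1‑enyl]‑2‑(triethylsilyloxymethyl)cyclobut‑2‑en‑1‑one (ring carbon C4 unassigned) | O=C1C(CO[Si](CC)(CC)CC)=C(Oc2c(OCc3ccccc3)cc(C)cc2CO[Si](C(C)C)(C(C)C)C(C)C)C1/C=C/[C@@H](O[Si](C)(C)C(C)(C)C)CC(C)(C)O[Si](C)(C)C(C)(C)C | intermediate (not isolated)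
25 | (3E,5E,7S)‑3‑[2‑(benzyloxy)‑4‑methyl‑6‑(triisopropylsilyloxymethyl)phenoxy]‑7,9‑bis(tert‑butyldimethylsilyloxy)‑9‑methyl‑2‑(triethylsilyloxymethyl)deca‑1,3,5‑trien‑1‑one (dienylketene) | O=C=C(CO[Si](CC)(CC)CC)/C(Oc1c(OCc2ccccc2)cc(C)cc1CO[Si](C(C)C)(C(C)C)C(C)C)=C\C=C\[C@@H](O[Si](C)(C)C(C)(C)C)CC(C)(C)O[Si](C)(C)C(C)(C)C | intermediate (not isolated)
26 | 3‑[2‑(benzyloxy)‑4‑methyl‑6‑(triisopropylsilyloxymethyl)phenoxy]‑6‑[(1S)‑1,3‑bis(tert‑butyldimethylsilyloxy)‑3‑methylbutyl]‑2‑(triethylsilyloxymethyl)cyclohexa‑2,4‑dien‑1‑one (ring carbon C6 unassigned) | O=C1C(CO[Si](CC)(CC)CC)=C(Oc2c(OCc3ccccc3)cc(C)cc2CO[Si](C(C)C)(C(C)C)C(C)C)C=CC1[C@@H](O[Si](C)(C)C(C)(C)C)CC(C)(C)O[Si](C)(C)C(C)(C)C | intermediate (not isolated)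
27 | 3‑[2‑(benzyloxy)‑4‑methyl‑6‑(triisopropylsilyloxymethyl)phenoxy]‑6‑[(1S)‑1,3‑bis(tert‑butyldimethylsilyloxy)‑3‑methylbutyl]‑2‑(triethylsilyloxymethyl)phenol | Oc1c([C@@H](O[Si](C)(C)C(C)(C)C)CC(C)(C)O[Si](C)(C)C(C)(C)C)ccc(Oc2c(OCc3ccccc3)cc(C)cc2CO[Si](C(C)C)(C(C)C)C(C)C)c1CO[Si](CC)(CC)CC | intermediate
28 | {6‑[2‑(benzyloxy)‑4‑methyl‑6‑(triisopropylsilyloxymethyl)phenoxy]‑3‑[(1S)‑1,3‑bis(tert‑butyldimethylsilyloxy)‑3‑methylbutyl]‑2‑methoxybenzyloxy}triethylsilane | COc1c([C@@H](O[Si](C)(C)C(C)(C)C)CC(C)(C)O[Si](C)(C)C(C)(C)C)ccc(Oc2c(OCc3ccccc3)cc(C)cc2CO[Si](C(C)C)(C(C)C)C(C)C)c1CO[Si](CC)(CC)CC | intermediate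
29 | {6‑[2‑(benzyloxy)‑4‑methyl‑6‑(triisopropylsilyloxymethyl)phenoxy]‑3‑[(1S)‑1,3‑bis(tert‑butyldimethylsilyloxy)‑3‑methylbutyl]‑2‑methoxyphenyl}methanol | COc1c([C@@H](O[Si](C)(C)C(C)(C)C)CC(C)(C)O[Si](C)(C)C(C)(C)C)ccc(Oc2c(OCc3ccccc3)cc(C)cc2CO[Si](C(C)C)(C(C)C)C(C)C)c1CO | intermediate
30 | 6‑[2‑(benzyloxy)‑4‑methyl‑6‑(triisopropylsilyloxymethyl)phenoxy]‑3‑[(1S)‑1,3‑bis(tert‑butyldimethylsilyloxy)‑3‑methylbutyl]‑2‑methoxybenzaldehyde | COc1c([C@@H](O[Si](C)(C)C(C)(C)C)CC(C)(C)O[Si](C)(C)C(C)(C)C)ccc(Oc2c(OCc3ccccc3)cc(C)cc2CO[Si](C(C)C)(C(C)C)C(C)C)c1C=O | intermediate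
31 | 6‑[2‑(benzyloxy)‑4‑methyl‑6‑(triisopropylsilyloxymethyl)phenoxy]‑3‑[(1S)‑1,3‑bis(tert‑butyldimethylsilyloxy)‑3‑methylbutyl]‑2‑methoxybenzoic acid | COc1c([C@@H](O[Si](C)(C)C(C)(C)C)CC(C)(C)O[Si](C)(C)C(C)(C)C)ccc(Oc2c(OCc3ccccc3)cc(C)cc2CO[Si](C(C)C)(C(C)C)C(C)C)c1C(=O)O | intermediate
32 | 6‑[2‑hydroxy‑4‑methyl‑6‑(triisopropylsilyloxymethyl)phenoxy]‑3‑[(1S)‑1,3‑bis(tert‑butyldimethylsilyloxy)‑3‑methylbutyl]‑2‑methoxybenzoic acid | COc1c([C@@H](O[Si](C)(C)C(C)(C)C)CC(C)(C)O[Si](C)(C)C(C)(C)C)ccc(Oc2c(O)cc(C)cc2CO[Si](C(C)C)(C(C)C)C(C)C)c1C(=O)O | intermediate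
33 | CNP0452050.2, 6‑[2‑hydroxy‑6‑(hydroxymethyl)‑4‑methylphenoxy]‑3‑[(1S)‑1,3‑dihydroxy‑3‑methylbutyl]‑2‑methoxybenzoic acid | COc1c([C@@H](O)CC(C)(C)O)ccc(Oc2c(O)cc(C)cc2CO)c1C(=O)O | target

**Step count**

Total: 19 steps. Longest linear sequence: 13 steps (steps 1–6 then 13–19; the ring B branch, steps 7–12 then 13–19, is equally long).

**Steps most likely to fail**

Step 13 (benzannulation). The internal aryloxyalkyne, hindered and inductively deactivated by the silyloxymethyl group, may capture vinylketene 23 too slowly. The ketene would then be lost to dimerisation or secondary photochemistry, or the TES group may migrate or be lost from the ortho‑hydroxybenzyl silyl ether during the thermal stage. The fallback sets out from 17 and 9 and comes back at 31; it also makes the formaldehyde addition of step 12 unnecessary. Compound 17 is taken with n‑BuLi to acetylide 20 as before but quenched with methanol, giving the terminal aryl ethynyl ether F1, the least hindered and most nucleophilic ketenophile of its class. Irradiation of 9 with F1 and then heating should give, through 23, the cyclobutenone F2, the dienylketene F3 and the cyclohexadienone F4, the C1‑unsubstituted phenol F5. Methylation (MeI, K2CO3) gives the resorcinol diether F6. Its C1–H lies between the methoxy and aryloxy oxygens and should be removed regioselectively by n‑BuLi (THF, −40 → −10 °C, directed ortho‑metalation) to give the aryllithium F7. Carboxylation with CO2 and acidification then give 31 directly, so the carboxyl carbon arrives after the ring is built and steps 14–17 fall away.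

Step 9 (dichlorovinyl ether). The phenoxide of 12 is flanked on both sides and deactivated by conjugation and chelation with the ortho‑formyl group. Its addition to dichloroacetylene may therefore be slow, and the aldehyde may be consumed by base‑mediated side reactions at 70 °C. The fallback sets out from 12 and comes back at 17 by inverting the order of events. Reduction of 12 with NaBH4 gives the hydroxymethyl phenol F8. Selective silylation of its primary alcohol (TIPSCl, imidazole, CH2Cl2, 0 °C; the di‑ortho‑substituted phenol is too hindered for the bulky silyl chloride) gives the phenol F9. Its non‑conjugated phenoxide should add to dichloroacetylene (trichloroethylene, K2CO3, DMF) far more readily, giving 17.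

Step 19 (global desilylation). The hindered tertiary silyl ether may be cleaved only slowly by basic fluoride, and the forcing conditions then needed may erode the polyanionic product and complicate its separation from ammonium salts. The fallback sets out from 31 and comes back at 33 by inverting the end game. The three silyl groups are removed from the benzyl ether 31 with acidic fluoride (HF·pyridine, pyridine/THF), which cleaves tertiary silyl ethers without generating a phenoxide, to give the benzyl‑protected triol acid F10. The aryl benzyl ether is then hydrogenolysed last (H2, Pd/C, EtOAc, neutral, short contact time). The risk moved to that last step is hydrogenolysis of the free benzylic C–O bonds, which neutral conditions and close monitoring should limit.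

**Further compounds**

F1 | step 13 | {3‑(benzyloxy)‑2‑(ethynyloxy)‑5‑methylbenzyloxy}triisopropylsilane | Cc1cc(CO[Si](C(C)C)(C(C)C)C(C)C)c(OC#C)c(OCc2ccccc2)c1
F2 | step 13 | 3‑[2‑(benzyloxy)‑4‑methyl‑6‑(triisopropylsilyloxymethyl)phenoxy]‑4‑[(1E,3S)‑3,5‑bis(tert‑butyldimethylsilyloxy)‑5‑methylhex‑1‑enyl]cyclobut‑2‑en‑1‑one | O=C1C=C(Oc2c(OCc3ccccc3)cc(C)cc2CO[Si](C(C)C)(C(C)C)C(C)C)C1/C=C/[C@@H](O[Si](C)(C)C(C)(C)C)CC(C)(C)O[Si](C)(C)C(C)(C)C
F3 | step 13 | (3E,5E,7S)‑3‑[2‑(benzyloxy)‑4‑methyl‑6‑(triisopropylsilyloxymethyl)phenoxy]‑7,9‑bis(tert‑butyldimethylsilyloxy)‑9‑methyldeca‑1,3,5‑trien‑1‑one | O=C=C/C(Oc1c(OCc2ccccc2)cc(C)cc1CO[Si](C(C)C)(C(C)C)C(C)C)=C\C=C\[C@@H](O[Si](C)(C)C(C)(C)C)CC(C)(C)O[Si](C)(C)C(C)(C)C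
F4 | step 13 | 3‑[2‑(benzyloxy)‑4‑methyl‑6‑(triisopropylsilyloxymethyl)phenoxy]‑6‑[(1S)‑1,3‑bis(tert‑butyldimethylsilyloxy)‑3‑methylbutyl]cyclohexa‑2,4‑dien‑1‑one | O=C1C=C(Oc2c(OCc3ccccc3)cc(C)cc2CO[Si](C(C)C)(C(C)C)C(C)C)C=CC1[C@@H](O[Si](C)(C)C(C)(C)C)CC(C)(C)O[Si](C)(C)C(C)(C)C
F5 | step 13 | 5‑[2‑(benzyloxy)‑4‑methyl‑6‑(triisopropylsilyloxymethyl)phenoxy]‑2‑[(1S)‑1,3‑bis(tert‑butyldimethylsilyloxy)‑3‑methylbutyl]phenol | Oc1cc(Oc2c(OCc3ccccc3)cc(C)cc2CO[Si](C(C)C)(C(C)C)C(C)C)ccc1[C@@H](O[Si](C)(C)C(C)(C)C)CC(C)(C)O[Si](C)(C)C(C)(C)C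
F6 | step 13 | methyl ether of F5, 4‑[2‑(benzyloxy)‑4‑methyl‑6‑(triisopropylsilyloxymethyl)phenoxy]‑1‑[(1S)‑1,3‑bis(tert‑butyldimethylsilyloxy)‑3‑methylbutyl]‑2‑methoxybenzene | COc1cc(Oc2c(OCc3ccccc3)cc(C)cc2CO[Si](C(C)C)(C(C)C)C(C)C)ccc1[C@@H](O[Si](C)(C)C(C)(C)C)CC(C)(C)O[Si](C)(C)C(C)(C)C
F7 | step 13 | {6‑[2‑(benzyloxy)‑4‑methyl‑6‑(triisopropylsilyloxymethyl)phenoxy]‑3‑[(1S)‑1,3‑bis(tert‑butyldimethylsilyloxy)‑3‑methylbutyl]‑2‑methoxyphenyl}lithium | COc1c([Li])c(Oc2c(OCc3ccccc3)cc(C)cc2CO[Si](C(C)C)(C(C)C)C(C)C)ccc1[C@@H](O[Si](C)(C)C(C)(C)C)CC(C)(C)O[Si](C)(C)C(C)(C)C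
F8 | step 9 | 2‑(benzyloxy)‑6‑(hydroxymethyl)‑4‑methylphenol | Cc1cc(CO)c(O)c(OCc2ccccc2)c1
F9 | step 9 | 2‑(benzyloxy)‑4‑methyl‑6‑(triisopropylsilyloxymethyl)phenol | Cc1cc(CO[Si](C(C)C)(C(C)C)C(C)C)c(O)c(OCc2ccccc2)c1
F10 | step 19 | 6‑[2‑(benzyloxy)‑6‑(hydroxymethyl)‑4‑methylphenoxy]‑3‑[(1S)‑1,3‑dihydroxy‑3‑methylbutyl]‑2‑methoxybenzoic acid | COc1c([C@@H](O)CC(C)(C)O)ccc(Oc2c(OCc3ccccc3)cc(C)cc2CO)c1C(=O)O
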